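**Plan**

1. Retrosynthesis: ring C is opened at O1–C2 and C3–C4 in one cut (chromanone numbering), leaving a ring A salicylaldehyde and a ring B aryl alkynyl methyl ether; the aryl–alkyne bond, the aryl–iodine bond and the two O-benzyl bonds are cut next.
2. Forward: ring B (methoxyhydroquinone) is benzylated, iodinated and joined to a methoxyethynyl unit; ring C is then closed onto the untouched ring A aldehyde, and hydrogenolysis frees the hydroquinone.
3. Enabling feature: the O1–C8a–C4a–C4 salicyl array of ring A. Phenolate O1 chelates rhodium so that the formyl C4–H bond adds across the alkyne (C3–C4), and the same O1 is then the Michael donor to C2. The alkynyl ether oxygen becomes the 3-methoxy group, so no atom is lost and no oxidation level needs adjusting.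
4. Stereochemistry: C2 (R) from a chiral bifunctional thiourea in the oxa-Michael stage of the key step; C3 (R) by equilibration to the trans, diequatorial isomer.
5. Helpers: benzyl ethers on O2' and O5' of ring B (they block benzofuran and flavylium formation), removed in the last step.

Key step: step 4

Assumption: of the pseudoenantiomeric quinidine- and quinine-derived thioureas, the member that delivers the 2R configuration is used.

**Step 1**
Reactants: 1 2-methoxybenzene-1,4-diol
Product: 2 1,4-bis(benzyloxy)-2-methoxybenzene
Conditions: BnBr (2.3 equiv), K2CO3 (3 equiv), DMF, 60 °C, under N2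
Reagents that add atoms: benzyl bromide, BrCc1ccccc1
Why: Williamson ether synthesis; both phenolates are alkylated, and the benzyl groups mask O2' and O5' of ring B so that the later alkyne and enone cannot close onto O2'.

**Step 2**
Reactants: 2 1,4-bis(benzyloxy)-2-methoxybenzene
Product: 3 1,4-bis(benzyloxy)-2-iodo-5-methoxybenzene
Conditions: NIS (1.05 equiv), CF3CO2H (10 mol %), MeCN, 0 °C to rt, dark
Reagents that add atoms: N-iodosuccinimide, O=C1CCC(=O)N1I
Why: Electrophilic aromatic iodination; the position para to the methoxy group and ortho to a benzyloxy group is the only one that is doubly activated and unhindered, as in the halogenation of 1,2,4-trialkoxybenzenes.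

**Step 3**
Reactants: 3 1,4-bis(benzyloxy)-2-iodo-5-methoxybenzene, 4 2-chloro-1,1-dimethoxyethane
Product: 7 1,4-bis(benzyloxy)-2-methoxy-5-(methoxyethynyl)benzene, via lithium methoxyacetylide 5 (not isolated), via (methoxyethynyl)zinc chloride 6 (not isolated)
Conditions: 4 (1.3 equiv), LiN(iPr)2 (3.9 equiv), THF, −78 to 0 °C; ZnCl2 (1.4 equiv), 0 °C; then 3, Pd(PPh3)4 (5 mol %), rt to 40 °C; aq. NaHCO3 work-up, Et3N-treated silica
Reagents that add atoms: none
Why: Twofold base-induced elimination (methanol, then HCl) and deprotonation turn 4 into lithium methoxyacetylide, which after transmetalation to zinc should undergo Negishi coupling with the aryl iodide under zerovalent palladium, a known route to aryl alkynyl ethers.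

**Step 4**
Reactants: 7 1,4-bis(benzyloxy)-2-methoxy-5-(methoxyethynyl)benzene, 8 2-hydroxy-4,6-dimethoxybenzaldehyde
Product: 10 (2R,3R)-2-[2,5-bis(benzyloxy)-4-methoxyphenyl]-3,5,7-trimethoxy-2,3-dihydro-4H-chromen-4-one, via (Z)-α-methoxychalcone 9 (not isolated)
Conditions: [Rh(OMe)(cod)]2 (2.5 mol %), Fe(C5H4PPh2)2 (dppf, 5 mol %), toluene, 50–60 °C; then −20 °C, 9-amino-9-deoxy-epi-quinidine-derived or 9-amino-9-deoxy-epi-quinine-derived 3,5-bis(trifluoromethyl)phenyl thiourea (10 mol %, pseudoenantiomer chosen for the 2R configuration), then 0 °C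
Reagents that add atoms: none
Why: Proposed new method: phenolate O1 of 8 binds monovalent rhodium and directs oxidative addition of the formyl C–H bond to a chelated acyl(hydrido)rhodium species that resists decarbonylation; alkynyl ether 7 then inserts into Rh–H with hydrogen going to the aryl-bearing carbon and rhodium to the methoxy-bearing carbon, and C–C reductive elimination forms C3–C4 of (Z)-α-methoxychalcone 9 with every atom of both partners kept. The closest known reaction type is the rhodium-catalysed hydroacylation of internal alkynes with salicylaldehydes and its tandem use with base-induced oxa-Michael closure to trans-2,3-disubstituted chroman-4-ones; new here are the alkynyl ether as the alkyne partner and the relay to a chiral catalyst. Ring C closes by 6-endo-trig oxa-Michael addition of O1 to C2 of 9. C2 is set by the bifunctional thiourea, whose quinuclidine nitrogen takes up the phenol proton of O1 while the thiourea N–H bonds hold the C4 carbonyl oxygen next to the 3-methoxy oxygen, so that O1 should be delivered to one face of C2; C3 is set by thermodynamic control, because enolisation under the same amine lets the 3-methoxy group settle equatorial and trans to the equatorial aryl group. The step needs acyl-to-C3 regiochemistry, which the polarisation of the alkynyl ether secures (late-metal hydride and carbon–metal additions to alkynyl ethers place the metal on the oxygen-bearing carbon, as in palladium-catalysed hydrostannation to α-stannyl enol ethers), and it needs the uncatalysed ring closure to be slow, which the strong O–H···O=C hydrogen bond of 9 and the base-free rhodium methoxide precatalyst should secure.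

**Step 5**
Reactants: 10 (2R,3R)-2-[2,5-bis(benzyloxy)-4-methoxyphenyl]-3,5,7-trimethoxy-2,3-dihydro-4H-chromen-4-one
Product: 11 (2R,3R)-2-(2,5-dihydroxy-4-methoxyphenyl)-3,5,7-trimethoxy-2,3-dihydro-4H-chromen-4-one
Conditions: H2 (1 atm), Pd/C (10 wt % Pd), degassed EtOAc, rt; filtered under argon
Reagents that add atoms: none
Why: Hydrogenolysis of the two benzyl ethers on palladium under neutral conditions, which should leave the aryl ketone, the four methyl ethers and both stereocentres untouched.

**Compound list**

1 | 2-methoxybenzene-1,4-diol | COc1cc(O)ccc1O | starting material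
2 | 1,4-bis(benzyloxy)-2-methoxybenzene | COc1cc(OCc2ccccc2)ccc1OCc1ccccc1 | intermediate
3 | 1,4-bis(benzyloxy)-2-iodo-5-methoxybenzene | Ic1cc(OCc2ccccc2)c(OC)cc1OCc1ccccc1 | intermediate
4 | 2-chloro-1,1-dimethoxyethane | ClCC(OC)OC | starting material
5 | lithium methoxyacetylide | COC#C[Li] | intermediate
6 | (methoxyethynyl)zinc chloride | COC#C[Zn]Cl | intermediate
7 | 1,4-bis(benzyloxy)-2-methoxy-5-(methoxyethynyl)benzene | COC#Cc1cc(OCc2ccccc2)c(OC)cc1OCc1ccccc1 | intermediate
8 | 2-hydroxy-4,6-dimethoxybenzaldehyde | COc1cc(O)c(C=O)c(OC)c1 | starting material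
9 | (Z)-3-[2,5-bis(benzyloxy)-4-methoxyphenyl]-1-(2-hydroxy-4,6-dimethoxyphenyl)-2-methoxyprop-2-en-1-one | COc1cc(OC)c(C(=O)/C(OC)=C/c2cc(OCc3ccccc3)c(OC)cc2OCc2ccccc2)c(O)c1 | intermediate
10 | (2R,3R)-2-[2,5-bis(benzyloxy)-4-methoxyphenyl]-3,5,7-trimethoxy-2,3-dihydro-4H-chromen-4-one | COc1cc(OC)c2c(c1)O[C@H](c1cc(OCc3ccccc3)c(OC)cc1OCc1ccccc1)[C@@H](OC)C2=O | intermediate
11 | (2R,3R)-2-(2,5-dihydroxy-4-methoxyphenyl)-3,5,7-trimethoxy-2,3-dihydro-4H-chromen-4-one | COc1cc(OC)c2c(c1)O[C@H](c1cc(O)c(OC)cc1O)[C@@H](OC)C2=O | target

**Step count**

Total step count: 5. Longest linear sequence: 5 steps (1 → 2 → 3 → 7 → 10 → 11).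

**Steps most likely to fail**

1. Step 4 (Proposed new method). The alkynyl ether may insert with reversed regiochemistry, oligomerise at rhodium, or add the phenol O–H before hydroacylation. Ring closure may also occur outside the control of the chiral catalyst because rhodium and phosphine residues are present, which would lower enantiomeric purity. Fallback by known chemistry, setting out from 7: palladium-catalysed hydrostannation (Bu3SnH, Pd(PPh3)4, THF, 0 °C) places tin on the oxygen-bearing carbon and should give tributyl[(E)-2-[2,5-bis(benzyloxy)-4-methoxyphenyl]-1-methoxyethenyl]stannane F1. Stille acylation of F1 with 2-hydroxy-4,6-dimethoxybenzoyl chloride F2 (made from commercial 2-hydroxy-4,6-dimethoxybenzoic acid with (COCl)2 and a trace of DMF) under Pd(PPh3)4 in toluene at 60 °C forms C3–C4 with retention of alkene geometry. This comes back to the route at 9, which is purified and then closed with the same thiourea in a flask free of rhodium and phosphine to reach 10.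

2. Step 3. The zinc acetylide may be protonated before coupling, oxidative addition to the electron-rich, ortho-substituted iodide may be slow, and the alkynyl ether may be hydrated during isolation. Fallback setting out from 2: Friedel–Crafts acylation with methoxyacetyl chloride (SnCl4, CH2Cl2, −20 °C) at the same ring position should give 1-[2,5-bis(benzyloxy)-4-methoxyphenyl]-2-methoxyethan-1-one F3. Enolisation and triflation (LiN(SiMe3)2, PhNTf2, THF, −78 °C) should give (Z)-1-[2,5-bis(benzyloxy)-4-methoxyphenyl]-2-methoxyethenyl trifluoromethanesulfonate F4. Anti elimination of triflate with KOtBu (THF, −78 to 0 °C) comes back to the route at 7.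

3. Step 5. Over-reduction by hydrogenolysis of the benzylic C2–O1 bond next to the electron-rich ring B, air oxidation of the freed hydroquinone, or loss of configuration by ring opening at C2 may occur. Fallback setting out from 10: oxidative removal of both benzyl groups from the para-dialkoxy ring B with (NH4)2Ce(NO3)6 (tetravalent cerium; MeCN–H2O, 0 °C) should give 2-methoxy-5-[(2R,3R)-3,5,7-trimethoxy-4-oxo-3,4-dihydro-2H-chromen-2-yl]cyclohexa-2,5-diene-1,4-dione F5. Reduction of the quinone with Na2S2O4 (EtOAc–H2O, rt) comes back to the route at 11.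

**Further compounds**

F1 | step 4 | tributyl[(E)-2-[2,5-bis(benzyloxy)-4-methoxyphenyl]-1-methoxyethenyl]stannane | CCCC[Sn](CCCC)(CCCC)/C(OC)=C/c1cc(OCc2ccccc2)c(OC)cc1OCc1ccccc1
F2 | step 4 | 2-hydroxy-4,6-dimethoxybenzoyl chloride | COc1cc(O)c(C(Cl)=O)c(OC)c1
F3 | step 3 | 1-[2,5-bis(benzyloxy)-4-methoxyphenyl]-2-methoxyethan-1-one | COCC(=O)c1cc(OCc2ccccc2)c(OC)cc1OCc1ccccc1
F4 | step 3 | (Z)-1-[2,5-bis(benzyloxy)-4-methoxyphenyl]-2-methoxyethenyl trifluoromethanesulfonate | CO/C=C(\OS(=O)(=O)C(F)(F)F)c1cc(OCc2ccccc2)c(OC)cc1OCc1ccccc1
F5 | step 5 | 2-methoxy-5-[(2R,3R)-3,5,7-trimethoxy-4-oxo-3,4-dihydro-2H-chromen-2-yl]cyclohexa-2,5-diene-1,4-dione | COc1cc(OC)c2c(c1)O[C@H](C1=CC(=O)C(OC)=CC1=O)[C@@H](OC)C2=O
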